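- The trap is the smooth decay of the electrophile. It looks pseudo-first-order, and a rate constant says nothing about how much nucleophile a flask still holds.

| setting | delta | eta | Saturday's | Wednesday's | Monday's |
|---|---|---|---|---|---|
| electrophile | 0.0067 M | 0.0050 M | 0.010 M | 0.010 M | 0.010 M |
| free base | 0.020 M | 0.020 M | 0.0200 M | 0.0340 M | 0.0260 M |
| solid nucleophile | 0.015 M | 0.015 M | 0.0150 M | 0.0150 M | 0.0150 M |
| remark | run made earlier | run made earlier |  |  |  |
| time |  |  | 10 d | 10 d | 10 d |

| run | time / d | electrophile / % | target / % |
|---|---|---|---|
| delta | 0.500 | 88.6 | 10.1 |
| delta | 0.833 | 80.8 | 15.8 |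
| delta | 1.25 | 71.0 | 23.0 |
| delta | 2.00 | 56.0 | 33.2 |
| delta | 4.00 | 29.4 | 49.7 |
| delta | 6.00 | 14.3 | 60.5 |
| eta | 1.04 | 75.5 | 21.9 |
| eta | 2.08 | 54.0 | 35.6 |
| eta | 3.00 | 39.3 | 44.6 |
| eta | 4.00 | 28.2 | 52.2 |
| eta | 5.00 | 20.1 | 58.5 |
| eta | 6.00 | 15.3 | 61.4 |

(standard deviation of a reading: 0.5 percentage points)

- the earlier runs were read with a standard deviation of 0.5 percentage points
- at the start none of the solid nucleophile is in solution
- a reading or a percentage of target counts all its forms, free or not
- no earlier run changes the charge of free base; that part of a forecast is a guess

- part of the electrophile that has reacted at the end, Saturday's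
- part of the electrophile that has reacted at the end, Wednesday's
- part of the electrophile that has reacted at the end, Monday's
- what raising the concentration of free base from its lowest to its highest value here does to the part of the electrophile that has reacted (changes below 5 percentage points count as none) (it falls / it rises / no change)

- Time comes first. Between 2.00 d and 6.00 d I read 0.341 d⁻¹ from the delta run. Carried from its 14.3% out to 10 d, that leaves 3.65%, so my own reckoning is 96.3% reacted.
- The electrophile charge comes next. At 6.00 d, delta reads 14.3% left and eta 15.3%, so by hand the charge barely moves the fraction.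
- That charge also sets what I carry: the reserve, 1.50 on Saturday's, meaning c(solid nucleophile) over c(electrophile) as charged.
- Delta has a reserve of 2.24 and eta 3.00, so Saturday's stands lower than either. The readings have not tested it there.
- Solid nucleophile is the setting I watch. If one nucleophile serves one electrophile, Saturday's keeps 0.500 of reserve spare. If each electrophile costs more, control passes from time to the reserve.
- Free base is a guess, since no run varies it. My 3.65% of headroom is smaller than the mark of 5 percentage points, so I expect no rise.
- The forecast gives 95%, 97% and 96% for Saturday's, Wednesday's and Monday's, with the trend no change. It adds: “Slight depletion could lower this a little”.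
- The flasks give 91.9%, 92.0% and 91.9% in that order, and the trend is no change, a change of 0.18 points. The forecast holds within its tolerance, though its 95% for Saturday's stands above the flask's 91.9%.

    electrophile + nucleophile → acid set free + target (k = 0.00360 M⁻¹ s⁻¹)
    solid nucleophile ⇌ nucleophile, rate k2*(cs2 - [nucleophile]) while solid is left; crystals form when [nucleophile] > cs2 (solubility = 0.940 mM, k = 2.50 × 10⁻⁴ s⁻¹)
    nucleophile + acid set free ⇌ protonated nucleophile, settled at all times (K = 4.30 × 10⁵ M⁻¹)
    crystals ⇌ target, rate k4*(cs4 - [target]) while solid is left; crystals form when [target] > cs4 (solubility = 1.60 mM, k = 0.00140 s⁻¹)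
    acid set free + free base ⇌ salt of the base, settled at all times (K = 65.0 M⁻¹)
    electrophile + target → side product (k = 4.10 × 10⁻⁴ M⁻¹ s⁻¹)

- At 10.0 d on Monday's, the path through nucleophile uses electrophile at 0.87 of the rate of the path through target, with solid nucleophile, the limiting reagent, at 0% and dissolved nucleophile at 1.59 × 10⁻⁴ M. Monday's reserve of 1.50 stands above the value at which its answer has moved by 5 points: 1.34 with solid nucleophile lowered to 0.0134 M, and 1.34 with electrophile raised to 0.0112 M. The neighbour with 0.0090 M of solid nucleophile has a reserve of 0.900, and at 10.0 d it has reacted 72.5%, with 27.5% of its electrophile left.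

Readings and results come from a simulation from invented constants, and the scatter is random.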